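**Assumptions**

- Aromatisation mode: the ketal carbon of the cycloadduct, which carries one methoxy and one trimethylsilyloxy group, is taken to collapse with loss of methanol on acidic work-up, so ring B is written as emerging with both phenols free.
- Sense of induction: the (1S,4S) enantiomer of the diene ligand is taken to deliver the alkenyl group to the enoate face that gives the (R) ester, by analogy with its behaviour towards other (E)-enoates; if the sense proves opposite, the (1R,4R) ligand is used and nothing else changes.

## Analysis of the target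

Caraganin B (23) is an isoflavone whose ring A carries the 5-hydroxyl (hydrogen-bonded to the C4 carbonyl) and the 7-methoxy group, and whose pyranone ring carries ring B at C3. Ring B is a resorcinol with hydroxyls at C2' and C4', hydrogens at C3' and C6', and at C5' the only stereocentre, Cα, which is (R) and bears a hydrogen, ring C (4-hydroxyphenyl) and an (E)-styryl arm ending in ring D (2,4-dimethoxyphenyl). With one stereocentre there is no relative configuration to control, but Cα–H is flanked by two arenes and an alkene, so strong base can remove it or move the double bond into conjugation, and either event destroys the centre. The electron-rich styrene sits next to the C4' phenol, so strong acid invites protonation and closure to a 4-arylflavan; hydrogenolysis is excluded by the alkene, and electrophilic oxidants must be used with care. Three methyl ethers must stay while four phenols are freed, which rules out late demethylation and calls for protecting groups that leave under near-neutral conditions. The real difficulty is the regio- and enantioselective attachment of a 1,3-diarylallyl unit to C5' of an electron-rich ring on which C3' and the oxygens compete. The strategy rests on the pattern of ring B: C2'(O)–C3'(H)–C4'(O)–C5'(Cα) is the four-carbon chain of a γ-substituted β-keto ester, and C1' (which must carry the future C3 of the chromone) and C6'(H) are the two carbons of a terminal acetylenic ketone, so ring B can be grown around a Cα that is already in place.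

## Retrosynthetic reasoning

**23 back to 22.** The last operation forms no skeletal bond. All four phenols of 23 are carried in 22 as tert-butyldimethylsilyl ethers and released together by buffered fluoride. Silyl ethers are chosen because their removal needs no acid (threat to the styrene beside the C4' phenol), no hydrogen (threat to the alkene) and no strong base (threat to Cα–H), and because the three methyl ethers are inert to fluoride.

**22 back to 21 and 20.** The C2=C3 double bond is cut as the elements of water, giving the tertiary alcohol 21. The C3–C4 bond of 21 is then cut between a ketone carbon (C3) and an aldehyde carbon (C4), giving the keto aldehyde 20. This cut makes C3 the carbonyl carbon and C2 the methyl carbon of an aryl methyl ketone, which is exactly what the construction of ring B leaves at C1'. Forward, an N-heterocyclic carbene must turn the ring A aldehyde into an acyl anion equivalent that adds to the ring B ketone. The stereocentre formed at C3 does not matter because the dehydration removes it.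

**20 back to 19, and to 16 and 18.** The O1–C2 ether bond is cut to the α-bromo ketone 16 and the phenol 18; the hydroxyl left in 19 is silylated afterwards to give 20. Ring A enters as 18 because its two hydroxyls are equivalent, so the etherification raises no regiochemical question, and the hydroxyl that remains becomes the C5 phenol. Compound 18 comes from 17 by methylation of the one hydroxyl that is not ortho to the formyl group.

**16 back to 14.** The carbon–bromine bond is cut, by way of the silyl enol ether 15, to the methyl ketone 14. One silylating operation on 14 protects the C2' and C4' phenols and forms the enol ether, so protection and activation cost a single step. The halogen must then reach the enol ether faster than the styrene, which low temperature should ensure.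

**14 back to 11 and 12 (the strategic disconnection).** Ring B is cut at C1'–C2' and at C5'–C6', by way of the cycloadduct 13. These bonds are chosen instead of the C5'–Cα bond because they divide ring B into a four-carbon diene 11 that already carries Cα with its configuration and a two-carbon dienophile 12 that already carries the acetyl group. Neither the site of attachment on ring B (C5' versus C3') nor the configuration of Cα then has to be controlled on an aromatic ring: the first follows from the connectivity of the diene and the second is brought in. Forward, the cycloaddition must take one orientation, and the adduct must shed the alkoxy group of its ketal carbon to become aromatic. The alkoxy group of 11 is methyl. It is expelled in the aromatisation and so needs no later removal, and unlike an allyl group it cannot undergo a [3,3] shift, which an O-allyl ketene acetal would suffer near room temperature.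

**11 back to 7.** Diene 11 is the bis(enol silyl ether) of the β-keto ester 9 and is reached through the mono-silylated enoate 10. Compound 9 is cut at its C2–C3 bond to the acid 7 and a malonate-type two-carbon unit, by way of the acyl intermediate 8. This homologation runs under neutral conditions with Cα two atoms from the reacting carbon.

**7 back to 3 and 5.** Acid 7 comes from its allyl ester 6, which can be cleaved without hydroxide. Ester 6 is cut at the bond between Cα and the styryl carbon, giving the cinnamate 3 and the alkenyl boronate 5. Cinnamate 3 already holds ring C, Cα as its β-carbon and the future C5' as its α-carbon, so one catalytic conjugate addition completes the substitution at Cα and sets its configuration on the simplest possible substrate. Forward, a chiral rhodium catalyst has to select one face of the enoate.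

**3 and 5 back to 1 and 4.** Cinnamate 3 is the silyl ether of the allyl ester 2 of p-coumaric acid (1). Boronate 5 is cut at its alkene to 2,4-dimethoxybenzaldehyde (4) and a one-carbon boron reagent, which gives the (E)-alkenyl boronate in one step.

## Alternatives that were turned down

**Alternative 1: acyl–arene closure of the pyranone at C4–C4a.**
- Disconnection and key step: the C4–C4a bond is cut to the (Z)-3-aryloxy-2-arylacrylic acid A1. Forward, anhydride activation lets the acyl carbon attack the 3,5-dimethoxyphenyl ether ortho to oxygen, giving 2',4'-bis(benzyloxy)-5'-bromo-5,7-dimethoxyisoflavone A2.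
- For: both ortho positions of the aryl ether are equivalent and doubly activated, so the closure has no regiochemical ambiguity, needs no catalyst, and creates no stereocentre that must later be erased. On the pyranone alone it is sturdier than the carbene closure used in the chosen route (step 14).
- Against: A2 holds only a bromine at C5', so the hard problem is postponed to the most valuable intermediate. Joining a secondary carbon that is benzylic twice over and allylic to an aryl halide with control of configuration is difficult, since 1,3-diarylallyl metal species are ambident (their termini carry different arenes) and configurationally labile. A2 also has a methyl ether at C5 that must be cleaved selectively before ring D brings two more methyl ethers. Its benzyl ethers cannot be removed by hydrogenolysis once the styrene is present, and Lewis-acid debenzylation endangers the acid-sensitive allyl phenol.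
- Comparison: the chosen route is less convergent and uses a more delicate pyranone closure. In exchange it sets Cα by a catalytic reaction on a simple cinnamate (3) and fixes its position on ring B by construction.

**Alternative 2: late pyranone closure at O1–C8a by fluoride displacement.**
- Disconnection and key step: the O1–C8a bond is cut to the α-formyl ketone A3. Forward, its enol oxygen displaces one of two equivalent ortho fluorines under mild carbonate base, giving the 5-fluoro-7-methoxyisoflavone A4 with the complete, allyl-protected side chain.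
- For: the closure is a simple substitution with no regiochemical question, no catalyst and no change of oxidation state, and the allyl ethers leave under zerovalent palladium without harming the styrene. On these points it is at least as strong as the chosen route's carbene closure followed by dehydration.
- Against: A4 still has fluorine where the C5 hydroxyl belongs. The exchange needs a second substitution by an oxygen nucleophile on a chromone that hard nucleophiles open at C2. A3 requires a ring B unit with a benzylic CH2–C(=O) link to ring A and the whole chiral side chain, so the question of how ring B acquires Cα at C5' is left unanswered. The Cα–H bond passes through several basic steps (formylation, carbonate closure, fluoride exchange).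
- Comparison: the chosen route answers the ring B question directly through the benzannulation of 11, and its ring A partner 18 delivers the C5 oxygen from the start.

**Alternative 3: carbene-catalysed closure of the pyranone at C3–C4 as the strategic step.**
- Disconnection and key step: the C3–C4 bond is cut. Forward, a triazolium-derived carbene converts the ring A aldehyde of a phenacyl ether into an acyl anion equivalent that adds to the ring B ketone, giving the 3-hydroxyisoflavanone A5, which has the same constitution as compound 21.
- For: the conditions are mild and compatible with silyl ethers, and the disconnection needs only an aryl methyl ketone and a salicylaldehyde. The chosen route adopts this closure unchanged as step 14, so on the pyranone the two are equal.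
- Against: as the step that carries the strategy it presupposes the 5'-substituted ketone with Cα already installed. If ring B were taken from a purchased resorcinol, Cα would have to be attached to C5' enantioselectively in competition with C3' (between the two oxygens) and with O-alkylation.
- Comparison: where the alternative would be shorter, it is so only if that arylation is solved. The chosen route places the risk in the construction of ring B from 11 and 12, which supplies the regiochemistry, the stereocentre and the ketone that the carbene closure needs.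

Key step: step 9

## Route

Step 1
Reactants: 1 p-coumaric acid
Product: 2 allyl (E)-3-(4-hydroxyphenyl)prop-2-enoate
Conditions: allyl bromide (1.1 equiv), KHCO3 (1.2 equiv), DMF, rt
Reagents that add atoms: allyl bromide, C=CCBr
Why: Carboxylate alkylation (SN2); hydrogencarbonate deprotonates only the carboxylic acid, so the phenol stays free and the (E)-alkene is untouched.

Step 2
Reactants: 2 allyl (E)-3-(4-hydroxyphenyl)prop-2-enoate
Product: 3 allyl (E)-3-[4-(tert-butyldimethylsilyloxy)phenyl]prop-2-enoate
Conditions: TBSCl (1.2 equiv), imidazole (2.5 equiv), DMF, rt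
Reagents that add atoms: tert-butyldimethylsilyl chloride, CC(C)(C)[Si](C)(C)Cl
Why: Imidazole-mediated silylation of a phenol; the silyl ether removes the acidic proton that would quench the organorhodium intermediate of step 4.

Step 3
Reactants: 4 2,4-dimethoxybenzaldehyde
Product: 5 (E)-2-[2-(2,4-dimethoxyphenyl)ethenyl]-4,4,5,5-tetramethyl-1,3,2-dioxaborolane
Conditions: CH2(Bpin)2 (1.2 equiv), lithium 2,2,6,6-tetramethylpiperidide (LiTMP, 1.2 equiv), THF, 0 °C; then 4, −78 °C → rt
Reagents that add atoms: bis[(pinacolato)boryl]methane, CC1(C)OB(CB2OC(C)(C)C(C)(C)O2)OC1(C)C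
Why: Boron-Wittig olefination; the lithiated geminal bis(boronate) adds to the aldehyde and the adduct loses a borate by syn elimination, which with aryl aldehydes gives the trans-alkenyl boronate.

Step 4
Reactants: 3 allyl (E)-3-[4-(tert-butyldimethylsilyloxy)phenyl]prop-2-enoate; 5 (E)-2-[2-(2,4-dimethoxyphenyl)ethenyl]-4,4,5,5-tetramethyl-1,3,2-dioxaborolane (1.5 equiv)
Product: 6 allyl (3R,4E)-3-[4-(tert-butyldimethylsilyloxy)phenyl]-5-(2,4-dimethoxyphenyl)pent-4-enoate
Conditions: [RhCl(C2H4)2]2 (2.5 mol%), (1S,4S)-2,5-diphenylbicyclo[2.2.2]octa-2,5-diene (5.5 mol%), KOH (0.1 equiv, aq.), 1,4-dioxane/H2O (10:1), 40 °C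
Reagents that add atoms: none
Why: Hayashi–Miyaura conjugate addition: the alkenyl group passes from boron to monovalent rhodium, the enoate inserts, and water protonates the rhodium enolate. Cα is set by the C2-symmetric diene ligand, whose phenyl groups allow the ester to bind through one face only, so the styryl group is delivered to the face that gives the (R) centre with retention of the (E)-alkene. Only a catalytic amount of hydroxide is used so that the aryl silyl ether and the ester survive.

Step 5
Reactants: 6 allyl (3R,4E)-3-[4-(tert-butyldimethylsilyloxy)phenyl]-5-(2,4-dimethoxyphenyl)pent-4-enoate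
Product: 7 (3R,4E)-3-[4-(tert-butyldimethylsilyloxy)phenyl]-5-(2,4-dimethoxyphenyl)pent-4-enoic acid
Conditions: Pd(PPh3)4 (3 mol%), morpholine (3 equiv), THF, rt; pH 4 buffer work-up
Reagents that add atoms: none
Why: Tsuji–Trost deallylation; zerovalent palladium ionises the allyl ester and morpholine captures the allyl group, so the acid is released without hydroxide (which would cleave the aryl silyl ether) and without strong acid.

Step 6
Reactants: 7 (3R,4E)-3-[4-(tert-butyldimethylsilyloxy)phenyl]-5-(2,4-dimethoxyphenyl)pent-4-enoic acid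
Product: 9 methyl (5R,6E)-5-[4-(tert-butyldimethylsilyloxy)phenyl]-7-(2,4-dimethoxyphenyl)-3-oxohept-6-enoate, via acyl Meldrum's acid 8 (not isolated)
Conditions: Meldrum's acid (1.1 equiv), DCC (1.1 equiv), DMAP (1.5 equiv), CH2Cl2, 0 °C → rt; filter, cold aq. KHSO4 wash; then MeOH, toluene, 80 °C
Reagents that add atoms: Meldrum's acid, CC1(C)OC(=O)CC(=O)O1; methanol, CO
Why: C-acylation of Meldrum's acid, then thermolysis to an acylketene that methanol traps with loss of acetone and carbon dioxide; the sequence is neutral and Cα is two atoms from the reacting carbon.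

Step 7
Reactants: 9 methyl (5R,6E)-5-[4-(tert-butyldimethylsilyloxy)phenyl]-7-(2,4-dimethoxyphenyl)-3-oxohept-6-enoate
Product: 10 methyl (2Z,5R,6E)-5-[4-(tert-butyldimethylsilyloxy)phenyl]-7-(2,4-dimethoxyphenyl)-3-(trimethylsilyloxy)hepta-2,6-dienoate
Conditions: TMSCl (1.5 equiv), Et3N (1.6 equiv), toluene, rt; filter under argon, concentrate
Reagents that add atoms: chlorotrimethylsilane, C[Si](C)(C)Cl
Why: Amine-mediated O-silylation of the enol of a β-keto ester; the chelated enol should give the (Z)-enoate, though this geometry has no consequence later.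

Step 8
Reactants: 10 methyl (2Z,5R,6E)-5-[4-(tert-butyldimethylsilyloxy)phenyl]-7-(2,4-dimethoxyphenyl)-3-(trimethylsilyloxy)hepta-2,6-dienoate
Product: 11 (3Z,5S,6E)-5-[4-(tert-butyldimethylsilyloxy)phenyl]-7-(2,4-dimethoxyphenyl)-1-methoxy-1,3-bis(trimethylsilyloxy)hepta-1,3,6-triene
Conditions: LiN(iPr)2 (LDA, 1.3 equiv), THF, −78 °C; TMSCl (1.5 equiv), −78 → 0 °C; concentrate, hexane, filter under argon; used at once
Reagents that add atoms: chlorotrimethylsilane, C[Si](C)(C)Cl
Why: Kinetic γ-deprotonation of the silyloxy enoate and O-silylation of the dienolate give the ketene-acetal diene, with the bulky Cα substituent expected trans to C2 (3Z). Cα–H is much less acidic and more hindered than the γ-CH2, so the centre is not touched; its descriptor changes to S only because the dienyl carbon now outranks the styryl carbon.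

Step 9
Reactants: 11 (3Z,5S,6E)-5-[4-(tert-butyldimethylsilyloxy)phenyl]-7-(2,4-dimethoxyphenyl)-1-methoxy-1,3-bis(trimethylsilyloxy)hepta-1,3,6-triene; 12 but-3-yn-2-one (2 equiv)
Product: 14 1-{5-[(1R,2E)-1-[4-(tert-butyldimethylsilyloxy)phenyl]-3-(2,4-dimethoxyphenyl)prop-2-en-1-yl]-2,4-dihydroxyphenyl}ethan-1-one, via cyclohexadiene cycloadduct 13 (not isolated)
Conditions: toluene, −78 °C → rt (45 °C if needed), no Lewis acid; then HCl (0.5 M aq.), THF, 0 °C
Reagents that add atoms: none
Why: Normal-electron-demand [4+2] cycloaddition of a ketene-acetal diene with an acetylenic ketone followed by aromatisation; the closest known reaction type is the resorcinol synthesis from 1-alkoxy-1,3-bis(silyloxy)-1,3-dienes and alkynones or alkynoates. The diene is polarised towards C4 (the carbon bearing Cα) and the ynone towards its terminal carbon, so a strongly asynchronous transition state forms C5'–C6' first and C1'–C2' second, which places the acetyl group beside the former ketene-acetal carbon. Ring B closes as a six-membered carbocycle in this one intermolecular cycloaddition, giving the cyclohexa-1,4-diene 13. In 13 the ketal carbon carries methoxy and silyloxy groups and the opposite sp3 carbon a hydrogen; on acidic work-up the ketal collapses with loss of methanol, the dienone tautomerises and the silyl enol ether hydrolyses, so the arene forms without an oxidant and both phenols emerge free. No stereocentre is created, since both sp3 ring carbons of 13 become sp2, and Cα keeps its configuration because it lies outside the reacting π system and meets neither strong base nor strong acid. The step needs regioselectivity, which the matched polarisation secures, and it needs closure through the ketal carbon C1 and not through C2 onto the ketone, which would give a salicylate; the absence of a Lewis acid and the (3Z) geometry, which lets the diene reach the s-cis conformation with the bulky group outside, favour the cycloaddition.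

Step 10
Reactants: 14 1-{5-[(1R,2E)-1-[4-(tert-butyldimethylsilyloxy)phenyl]-3-(2,4-dimethoxyphenyl)prop-2-en-1-yl]-2,4-dihydroxyphenyl}ethan-1-one
Product: 16 2-bromo-1-{2,4-bis(tert-butyldimethylsilyloxy)-5-[(1R,2E)-1-[4-(tert-butyldimethylsilyloxy)phenyl]-3-(2,4-dimethoxyphenyl)prop-2-en-1-yl]phenyl}ethan-1-one, via silyl enol ether 15 (not isolated)
Conditions: TBSOTf (3.5 equiv), Et3N (5 equiv), CH2Cl2, 0 °C → rt; aq. NaHCO3 work-up; then NBS (1.05 equiv), THF, −78 °C
Reagents that add atoms: tert-butyldimethylsilyl triflate, CC(C)(C)[Si](C)(C)OS(=O)(=O)C(F)(F)F; N-bromosuccinimide, O=C1CCC(=O)N1Br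
Why: Silyl triflate and amine silylate both phenols and convert the methyl ketone into its silyl enol ether in one operation; α-bromination of the enol ether then gives the bromoketone. A silyl enol ether reacts with the bromine source at −78 °C far faster than a styrene or a dimethoxyarene does, which should keep the side chain and ring D intact.

Step 11
Reactants: 17 2,4,6-trihydroxybenzaldehyde
Product: 18 2,6-dihydroxy-4-methoxybenzaldehyde
Conditions: Me2SO4 (1.0 equiv), K2CO3 (1.0 equiv), acetone, 0 °C → rt
Reagents that add atoms: dimethyl sulfate, COS(=O)(=O)OC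
Why: Selective O-methylation; the 4-hydroxyl is the only one not hydrogen-bonded to the formyl group and gives the best-stabilised phenoxide, so one equivalent of the methylating agent should go there; any dimethyl ether is removed by chromatography.

Step 12
Reactants: 16 2-bromo-1-{2,4-bis(tert-butyldimethylsilyloxy)-5-[(1R,2E)-1-[4-(tert-butyldimethylsilyloxy)phenyl]-3-(2,4-dimethoxyphenyl)prop-2-en-1-yl]phenyl}ethan-1-one; 18 2,6-dihydroxy-4-methoxybenzaldehyde (1.5 equiv)
Product: 19 2-(2-{2,4-bis(tert-butyldimethylsilyloxy)-5-[(1R,2E)-1-[4-(tert-butyldimethylsilyloxy)phenyl]-3-(2,4-dimethoxyphenyl)prop-2-en-1-yl]phenyl}-2-oxoethoxy)-6-hydroxy-4-methoxybenzaldehyde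
Conditions: K2CO3 (1.1 equiv), acetone, 0 °C → rt
Reagents that add atoms: none
Why: Williamson etherification of an acidic, formyl-activated phenol with a phenacyl bromide, fast at room temperature. The two hydroxyls of 18 are equivalent and the one left after the first alkylation is tied up in a hydrogen bond, which together with the excess of 18 should stop the reaction at the mono-ether; low temperature avoids aldol closure to a benzofuran.

Step 13
Reactants: 19 2-(2-{2,4-bis(tert-butyldimethylsilyloxy)-5-[(1R,2E)-1-[4-(tert-butyldimethylsilyloxy)phenyl]-3-(2,4-dimethoxyphenyl)prop-2-en-1-yl]phenyl}-2-oxoethoxy)-6-hydroxy-4-methoxybenzaldehyde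
Product: 20 2-(2-{2,4-bis(tert-butyldimethylsilyloxy)-5-[(1R,2E)-1-[4-(tert-butyldimethylsilyloxy)phenyl]-3-(2,4-dimethoxyphenyl)prop-2-en-1-yl]phenyl}-2-oxoethoxy)-6-(tert-butyldimethylsilyloxy)-4-methoxybenzaldehyde
Conditions: TBSCl (1.5 equiv), imidazole (3 equiv), DMAP (0.1 equiv), DMF, rt
Reagents that add atoms: tert-butyldimethylsilyl chloride, CC(C)(C)[Si](C)(C)Cl
Why: Silylation of the remaining phenol; it removes an acidic proton that would consume the carbene catalyst of step 14 and deactivate the aldehyde as its phenoxide.

Step 14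
Reactants: 20 2-(2-{2,4-bis(tert-butyldimethylsilyloxy)-5-[(1R,2E)-1-[4-(tert-butyldimethylsilyloxy)phenyl]-3-(2,4-dimethoxyphenyl)prop-2-en-1-yl]phenyl}-2-oxoethoxy)-6-(tert-butyldimethylsilyloxy)-4-methoxybenzaldehyde
Product: 21 3-{2,4-bis(tert-butyldimethylsilyloxy)-5-[(1R,2E)-1-[4-(tert-butyldimethylsilyloxy)phenyl]-3-(2,4-dimethoxyphenyl)prop-2-en-1-yl]phenyl}-5-(tert-butyldimethylsilyloxy)-3-hydroxy-7-methoxychroman-4-one (both C3 epimers)
Conditions: 2-(pentafluorophenyl)-6,7-dihydro-5H-pyrrolo[2,1-c][1,2,4]triazol-2-ium tetrafluoroborate (15 mol%), DBU (12 mol%), THF, rt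
Reagents that add atoms: none
Why: Intramolecular crossed aldehyde–ketone benzoin reaction; the carbene adds to the aldehyde, the resulting acyl anion equivalent attacks the ketone through a six-membered transition state, and the catalyst is released. The new C3 centre forms without control, which is acceptable because step 15 removes it.

Step 15
Reactants: 21 3-{2,4-bis(tert-butyldimethylsilyloxy)-5-[(1R,2E)-1-[4-(tert-butyldimethylsilyloxy)phenyl]-3-(2,4-dimethoxyphenyl)prop-2-en-1-yl]phenyl}-5-(tert-butyldimethylsilyloxy)-3-hydroxy-7-methoxychroman-4-one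
Product: 22 3-{2,4-bis(tert-butyldimethylsilyloxy)-5-[(1R,2E)-1-[4-(tert-butyldimethylsilyloxy)phenyl]-3-(2,4-dimethoxyphenyl)prop-2-en-1-yl]phenyl}-5-(tert-butyldimethylsilyloxy)-7-methoxy-4H-chromen-4-one
Conditions: SOCl2 (1.5 equiv), pyridine (6 equiv), CH2Cl2, 0 °C
Reagents that add atoms: none
Why: Dehydration of a tertiary benzylic alcohol through its chlorosulfite; loss of a C2 hydrogen gives the conjugated chromone, and excess pyridine keeps the medium non-acidic so the styrene is not protonated.

Step 16
Reactants: 22 3-{2,4-bis(tert-butyldimethylsilyloxy)-5-[(1R,2E)-1-[4-(tert-butyldimethylsilyloxy)phenyl]-3-(2,4-dimethoxyphenyl)prop-2-en-1-yl]phenyl}-5-(tert-butyldimethylsilyloxy)-7-methoxy-4H-chromen-4-one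
Product: 23 caraganin B, 3-{2,4-dihydroxy-5-[(1R,2E)-3-(2,4-dimethoxyphenyl)-1-(4-hydroxyphenyl)prop-2-en-1-yl]phenyl}-5-hydroxy-7-methoxy-4H-chromen-4-one
Conditions: Bu4NF (5 equiv), AcOH (5 equiv), THF, 0 °C → rt
Reagents that add atoms: none
Why: Fluoride cleavage of four aryl silyl ethers; acetic acid buffers the phenoxides so that neither Cα–H nor the chromone meets strong base, and the methyl ethers are inert.

## Compound list

1 | p-coumaric acid, (E)-3-(4-hydroxyphenyl)prop-2-enoic acid | OC(=O)/C=C/c1ccc(O)cc1 | starting material
2 | allyl (E)-3-(4-hydroxyphenyl)prop-2-enoate | C=CCOC(=O)/C=C/c1ccc(O)cc1 | intermediate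
3 | allyl (E)-3-[4-(tert-butyldimethylsilyloxy)phenyl]prop-2-enoate | C=CCOC(=O)/C=C/c1ccc(O[Si](C)(C)C(C)(C)C)cc1 | intermediate
4 | 2,4-dimethoxybenzaldehyde | COc1ccc(C=O)c(OC)c1 | starting material
5 | (E)-2-[2-(2,4-dimethoxyphenyl)ethenyl]-4,4,5,5-tetramethyl-1,3,2-dioxaborolane | COc1ccc(/C=C/B2OC(C)(C)C(C)(C)O2)c(OC)c1 | intermediate
6 | allyl (3R,4E)-3-[4-(tert-butyldimethylsilyloxy)phenyl]-5-(2,4-dimethoxyphenyl)pent-4-enoate | COc1ccc(/C=C/[C@H](c2ccc(O[Si](C)(C)C(C)(C)C)cc2)CC(=O)OCC=C)c(OC)c1 | intermediate
7 | (3R,4E)-3-[4-(tert-butyldimethylsilyloxy)phenyl]-5-(2,4-dimethoxyphenyl)pent-4-enoic acid | COc1ccc(/C=C/[C@H](c2ccc(O[Si](C)(C)C(C)(C)C)cc2)CC(=O)O)c(OC)c1 | intermediate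
8 | 5-{(3R,4E)-3-[4-(tert-butyldimethylsilyloxy)phenyl]-5-(2,4-dimethoxyphenyl)-1-hydroxypent-4-en-1-ylidene}-2,2-dimethyl-1,3-dioxane-4,6-dione (acyl Meldrum's acid, enol form) | COc1ccc(/C=C/[C@H](c2ccc(O[Si](C)(C)C(C)(C)C)cc2)CC(O)=C2C(=O)OC(C)(C)OC2=O)c(OC)c1 | intermediate (not isolated)
9 | methyl (5R,6E)-5-[4-(tert-butyldimethylsilyloxy)phenyl]-7-(2,4-dimethoxyphenyl)-3-oxohept-6-enoate | COc1ccc(/C=C/[C@H](c2ccc(O[Si](C)(C)C(C)(C)C)cc2)CC(=O)CC(=O)OC)c(OC)c1 | intermediate
10 | methyl (2Z,5R,6E)-5-[4-(tert-butyldimethylsilyloxy)phenyl]-7-(2,4-dimethoxyphenyl)-3-(trimethylsilyloxy)hepta-2,6-dienoate | COc1ccc(/C=C/[C@H](c2ccc(O[Si](C)(C)C(C)(C)C)cc2)C/C(O[Si](C)(C)C)=C/C(=O)OC)c(OC)c1 | intermediate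
11 | (3Z,5S,6E)-5-[4-(tert-butyldimethylsilyloxy)phenyl]-7-(2,4-dimethoxyphenyl)-1-methoxy-1,3-bis(trimethylsilyloxy)hepta-1,3,6-triene (geometry at C1=C2 undefined and without consequence) | COc1ccc(/C=C/[C@H](c2ccc(O[Si](C)(C)C(C)(C)C)cc2)/C=C(\O[Si](C)(C)C)C=C(OC)O[Si](C)(C)C)c(OC)c1 | intermediate
12 | but-3-yn-2-one | CC(=O)C#C | starting material
13 | 1-{3-[(1S,2E)-1-[4-(tert-butyldimethylsilyloxy)phenyl]-3-(2,4-dimethoxyphenyl)prop-2-en-1-yl]-6-methoxy-4,6-bis(trimethylsilyloxy)cyclohexa-1,4-dien-1-yl}ethan-1-one (mixture at the two sp3 ring carbons) | COc1ccc(/C=C/[C@H](c2ccc(O[Si](C)(C)C(C)(C)C)cc2)C2C=C(C(C)=O)C(OC)(O[Si](C)(C)C)C=C2O[Si](C)(C)C)c(OC)c1 | intermediate (not isolated)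
14 | 1-{5-[(1R,2E)-1-[4-(tert-butyldimethylsilyloxy)phenyl]-3-(2,4-dimethoxyphenyl)prop-2-en-1-yl]-2,4-dihydroxyphenyl}ethan-1-one | COc1ccc(/C=C/[C@H](c2ccc(O[Si](C)(C)C(C)(C)C)cc2)c2cc(C(C)=O)c(O)cc2O)c(OC)c1 | intermediate
15 | tert-butyldimethylsilyl enol ether of the 2,4-bis-O-silylated ketone: tert-butyl[(1-{2,4-bis(tert-butyldimethylsilyloxy)-5-[(1R,2E)-1-[4-(tert-butyldimethylsilyloxy)phenyl]-3-(2,4-dimethoxyphenyl)prop-2-en-1-yl]phenyl}ethenyl)oxy]dimethylsilane | COc1ccc(/C=C/[C@H](c2ccc(O[Si](C)(C)C(C)(C)C)cc2)c2cc(C(=C)O[Si](C)(C)C(C)(C)C)c(O[Si](C)(C)C(C)(C)C)cc2O[Si](C)(C)C(C)(C)C)c(OC)c1 | intermediate (not isolated)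
16 | 2-bromo-1-{2,4-bis(tert-butyldimethylsilyloxy)-5-[(1R,2E)-1-[4-(tert-butyldimethylsilyloxy)phenyl]-3-(2,4-dimethoxyphenyl)prop-2-en-1-yl]phenyl}ethan-1-one | COc1ccc(/C=C/[C@H](c2ccc(O[Si](C)(C)C(C)(C)C)cc2)c2cc(C(=O)CBr)c(O[Si](C)(C)C(C)(C)C)cc2O[Si](C)(C)C(C)(C)C)c(OC)c1 | intermediate
17 | 2,4,6-trihydroxybenzaldehyde | O=Cc1c(O)cc(O)cc1O | starting material
18 | 2,6-dihydroxy-4-methoxybenzaldehyde | COc1cc(O)c(C=O)c(O)c1 | intermediate
19 | 2-(2-{2,4-bis(tert-butyldimethylsilyloxy)-5-[(1R,2E)-1-[4-(tert-butyldimethylsilyloxy)phenyl]-3-(2,4-dimethoxyphenyl)prop-2-en-1-yl]phenyl}-2-oxoethoxy)-6-hydroxy-4-methoxybenzaldehyde | COc1ccc(/C=C/[C@H](c2ccc(O[Si](C)(C)C(C)(C)C)cc2)c2cc(C(=O)COc3cc(OC)cc(O)c3C=O)c(O[Si](C)(C)C(C)(C)C)cc2O[Si](C)(C)C(C)(C)C)c(OC)c1 | intermediate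
20 | 2-(2-{2,4-bis(tert-butyldimethylsilyloxy)-5-[(1R,2E)-1-[4-(tert-butyldimethylsilyloxy)phenyl]-3-(2,4-dimethoxyphenyl)prop-2-en-1-yl]phenyl}-2-oxoethoxy)-6-(tert-butyldimethylsilyloxy)-4-methoxybenzaldehyde | COc1ccc(/C=C/[C@H](c2ccc(O[Si](C)(C)C(C)(C)C)cc2)c2cc(C(=O)COc3cc(OC)cc(O[Si](C)(C)C(C)(C)C)c3C=O)c(O[Si](C)(C)C(C)(C)C)cc2O[Si](C)(C)C(C)(C)C)c(OC)c1 | intermediate
21 | 3-{2,4-bis(tert-butyldimethylsilyloxy)-5-[(1R,2E)-1-[4-(tert-butyldimethylsilyloxy)phenyl]-3-(2,4-dimethoxyphenyl)prop-2-en-1-yl]phenyl}-5-(tert-butyldimethylsilyloxy)-3-hydroxy-7-methoxychroman-4-one (both C3 epimers) | COc1ccc(/C=C/[C@H](c2ccc(O[Si](C)(C)C(C)(C)C)cc2)c2cc(C3(O)COc4cc(OC)cc(O[Si](C)(C)C(C)(C)C)c4C3=O)c(O[Si](C)(C)C(C)(C)C)cc2O[Si](C)(C)C(C)(C)C)c(OC)c1 | intermediate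
22 | 3-{2,4-bis(tert-butyldimethylsilyloxy)-5-[(1R,2E)-1-[4-(tert-butyldimethylsilyloxy)phenyl]-3-(2,4-dimethoxyphenyl)prop-2-en-1-yl]phenyl}-5-(tert-butyldimethylsilyloxy)-7-methoxy-4H-chromen-4-one | COc1ccc(/C=C/[C@H](c2ccc(O[Si](C)(C)C(C)(C)C)cc2)c2cc(-c3coc4cc(OC)cc(O[Si](C)(C)C(C)(C)C)c4c3=O)c(O[Si](C)(C)C(C)(C)C)cc2O[Si](C)(C)C(C)(C)C)c(OC)c1 | intermediate
23 | caraganin B, 3-{2,4-dihydroxy-5-[(1R,2E)-3-(2,4-dimethoxyphenyl)-1-(4-hydroxyphenyl)prop-2-en-1-yl]phenyl}-5-hydroxy-7-methoxy-4H-chromen-4-one | COc1ccc(/C=C/[C@H](c2ccc(O)cc2)c2cc(-c3coc4cc(OC)cc(O)c4c3=O)c(O)cc2O)c(OC)c1 | target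

## Step count and least certain steps

Total: 16 steps. Longest linear sequence: 14 steps (1 → 2 → 3 → 6 → 7 → 9 → 10 → 11 → 14 → 16 → 19 → 20 → 21 → 22 → 23, that is steps 1, 2, 4–10 and 12–16). Steps 3 and 11 prepare the side components 5 and 18.

**Step 9 (key step).** The diene terminus C4 carries a branched, bulky substituent, so bond formation there may be slow. The ynone could then oligomerise, adventitious moisture could protonate the diene, or a stepwise path could divert through conjugate addition followed by aldol closure of C2 onto the ketone, which ends in a salicylate. Any 3E diene would not reach the s-cis conformation. If the ketal carbon expelled the silanol and not methanol, a methyl ether would be stranded at C2'. Fallback, setting out from 11 and returning at 14: the cycloaddition is run with N-methoxy-N-methylprop-2-ynamide in place of 12 (toluene, 80 °C, same acidic work-up). This should give 5-[(1R,2E)-1-[4-(tert-butyldimethylsilyloxy)phenyl]-3-(2,4-dimethoxyphenyl)prop-2-en-1-yl]-2,4-dihydroxy-N-methoxy-N-methylbenzamide F1. The dienophile then holds no ketone for the aldol diversion and is far less prone to oligomerise, and ring B is formed at the carboxamide oxidation level. Excess MeMgBr (THF, 0 °C; the phenoxides protect themselves) should convert F1 into the methyl ketone 14.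

**Step 4.** A β-aryl enoate is a weaker acceptor than an enone, so insertion into the alkenyl–rhodium bond may be slow enough for protodeboronation of 5 to consume the nucleophile. Facial discrimination may be incomplete, and hydroxide may remove the aryl silyl ether or hydrolyse the ester of 3 before addition. Fallback, setting out from 4 and returning at 7, replacing steps 1–5 by chirality transfer in a sigmatropic shift:
- Commercial tert-butyl(4-ethynylphenoxy)dimethylsilane is hydroborated with Cy2BH and transmetalated with Et2Zn, and the alkenylzinc is added to aldehyde 4 under catalysis by the enantiomer of 3-exo-morpholinoisoborneol that gives the (S) carbinol. This should give (1S,2E)-1-(2,4-dimethoxyphenyl)-3-[4-(tert-butyldimethylsilyloxy)phenyl]prop-2-en-1-ol F2.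
- Acetylation (Ac2O, Et3N, DMAP, 0 °C) should give the acetate (1S,2E)-1-(2,4-dimethoxyphenyl)-3-[4-(tert-butyldimethylsilyloxy)phenyl]prop-2-en-1-yl acetate F3, which ionises easily and is kept cold and base-washed.
- Ireland–Claisen rearrangement of F3 (LDA, TMSCl, THF, −78 °C → rt, mild aqueous work-up) passes through a chair transition state with both aryl groups equatorial. It should move the configuration from the carbinol carbon to Cα and give the (R) acid 7 with the (E)-styrene.

**Step 10.** The brominating agent is an electrophile in a molecule that holds an electron-rich styrene and ring D. Attack there, incomplete enol silylation, or loss of the C2' silyl ether followed by closure of the bromoketone to a benzofuranone would give mixtures. Fallback, setting out from 11 and returning at 19, using no electrophilic halogen: the amide F1 obtained as described under step 9 is silylated (TBSCl, imidazole, DMF) to 2,4-bis(tert-butyldimethylsilyloxy)-5-[(1R,2E)-1-[4-(tert-butyldimethylsilyloxy)phenyl]-3-(2,4-dimethoxyphenyl)prop-2-en-1-yl]-N-methoxy-N-methylbenzamide F4. Chloromethyllithium (ICH2Cl, MeLi·LiBr, THF, −78 °C) should add once to give 2-chloro-1-{2,4-bis(tert-butyldimethylsilyloxy)-5-[(1R,2E)-1-[4-(tert-butyldimethylsilyloxy)phenyl]-3-(2,4-dimethoxyphenyl)prop-2-en-1-yl]phenyl}ethan-1-one F5. F5 alkylates 18 (K2CO3, NaI cat., acetone) to give 19.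

**Step 14.** The aldehyde is flanked by two oxygen substituents, one a bulky silyl ether, so carbene addition may be retarded. The amidine base could then promote aldol condensation of the phenacyl ether to a 2-aroylbenzofuran or remove an aryl silyl group. Fallback, setting out from 20 and returning at 21, replacing the umpolung by reductive coupling and re-oxidation: SmI2 (2.5 equiv, THF, −78 °C; the aldehyde is the more easily reduced carbonyl, and the low temperature is meant to outrun reductive cleavage of the aryloxy ketone) should give the pinacol 3-{2,4-bis(tert-butyldimethylsilyloxy)-5-[(1R,2E)-1-[4-(tert-butyldimethylsilyloxy)phenyl]-3-(2,4-dimethoxyphenyl)prop-2-en-1-yl]phenyl}-5-(tert-butyldimethylsilyloxy)-7-methoxychromane-3,4-diol F6. Oxidation of its secondary benzylic alcohol (SO3·pyridine, DMSO, iPr2NEt, 0 °C), which does not cleave the glycol, should give 21.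

## Further compounds

F1 | step 9 | 5-[(1R,2E)-1-[4-(tert-butyldimethylsilyloxy)phenyl]-3-(2,4-dimethoxyphenyl)prop-2-en-1-yl]-2,4-dihydroxy-N-methoxy-N-methylbenzamide | COc1ccc(/C=C/[C@H](c2ccc(O[Si](C)(C)C(C)(C)C)cc2)c2cc(C(=O)N(C)OC)c(O)cc2O)c(OC)c1
F2 | step 4 | (1S,2E)-1-(2,4-dimethoxyphenyl)-3-[4-(tert-butyldimethylsilyloxy)phenyl]prop-2-en-1-ol | COc1ccc([C@@H](O)/C=C/c2ccc(O[Si](C)(C)C(C)(C)C)cc2)c(OC)c1
F3 | step 4 | (1S,2E)-1-(2,4-dimethoxyphenyl)-3-[4-(tert-butyldimethylsilyloxy)phenyl]prop-2-en-1-yl acetate | COc1ccc([C@@H](OC(C)=O)/C=C/c2ccc(O[Si](C)(C)C(C)(C)C)cc2)c(OC)c1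
F4 | step 10 | 2,4-bis(tert-butyldimethylsilyloxy)-5-[(1R,2E)-1-[4-(tert-butyldimethylsilyloxy)phenyl]-3-(2,4-dimethoxyphenyl)prop-2-en-1-yl]-N-methoxy-N-methylbenzamide | COc1ccc(/C=C/[C@H](c2ccc(O[Si](C)(C)C(C)(C)C)cc2)c2cc(C(=O)N(C)OC)c(O[Si](C)(C)C(C)(C)C)cc2O[Si](C)(C)C(C)(C)C)c(OC)c1
F5 | step 10 | 2-chloro-1-{2,4-bis(tert-butyldimethylsilyloxy)-5-[(1R,2E)-1-[4-(tert-butyldimethylsilyloxy)phenyl]-3-(2,4-dimethoxyphenyl)prop-2-en-1-yl]phenyl}ethan-1-one | COc1ccc(/C=C/[C@H](c2ccc(O[Si](C)(C)C(C)(C)C)cc2)c2cc(C(=O)CCl)c(O[Si](C)(C)C(C)(C)C)cc2O[Si](C)(C)C(C)(C)C)c(OC)c1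
F6 | step 14 | 3-{2,4-bis(tert-butyldimethylsilyloxy)-5-[(1R,2E)-1-[4-(tert-butyldimethylsilyloxy)phenyl]-3-(2,4-dimethoxyphenyl)prop-2-en-1-yl]phenyl}-5-(tert-butyldimethylsilyloxy)-7-methoxychromane-3,4-diol (mixture at C3 and C4) | COc1ccc(/C=C/[C@H](c2ccc(O[Si](C)(C)C(C)(C)C)cc2)c2cc(C3(O)COc4cc(OC)cc(O[Si](C)(C)C(C)(C)C)c4C3O)c(O[Si](C)(C)C(C)(C)C)cc2O[Si](C)(C)C(C)(C)C)c(OC)c1
A1 | alternative 1 | (Z)-2-[2,4-bis(benzyloxy)-5-bromophenyl]-3-(3,5-dimethoxyphenoxy)prop-2-enoic acid | OC(=O)/C(c1cc(Br)c(OCc2ccccc2)cc1OCc1ccccc1)=C\Oc1cc(OC)cc(OC)c1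
A2 | alternative 1 | 2',4'-bis(benzyloxy)-5'-bromo-5,7-dimethoxyisoflavone | COc1cc(OC)c2c(c1)occ(-c1cc(Br)c(OCc3ccccc3)cc1OCc1ccccc1)c2=O
A3 | alternative 2 | 2-{2,4-bis(allyloxy)-5-[(1R,2E)-1-[4-(allyloxy)phenyl]-3-(2,4-dimethoxyphenyl)prop-2-en-1-yl]phenyl}-3-(2,6-difluoro-4-methoxyphenyl)-3-oxopropanal | COc1ccc(/C=C/[C@H](c2ccc(OCC=C)cc2)c2cc(C(C=O)C(=O)c3c(F)cc(OC)cc3F)c(OCC=C)cc2OCC=C)c(OC)c1
A4 | alternative 2 | 2',4'-bis(allyloxy)-5'-[(1R,2E)-1-[4-(allyloxy)phenyl]-3-(2,4-dimethoxyphenyl)prop-2-en-1-yl]-5-fluoro-7-methoxyisoflavone | COc1ccc(/C=C/[C@H](c2ccc(OCC=C)cc2)c2cc(-c3coc4cc(OC)cc(F)c4c3=O)c(OCC=C)cc2OCC=C)c(OC)c1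
A5 | alternative 3 | 3-{2,4-bis(tert-butyldimethylsilyloxy)-5-[(1R,2E)-1-[4-(tert-butyldimethylsilyloxy)phenyl]-3-(2,4-dimethoxyphenyl)prop-2-en-1-yl]phenyl}-5-(tert-butyldimethylsilyloxy)-3-hydroxy-7-methoxychroman-4-one | COc1ccc(/C=C/[C@H](c2ccc(O[Si](C)(C)C(C)(C)C)cc2)c2cc(C3(O)COc4cc(OC)cc(O[Si](C)(C)C(C)(C)C)c4C3=O)c(O[Si](C)(C)C(C)(C)C)cc2O[Si](C)(C)C(C)(C)C)c(OC)c1
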